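**Retrosynthetic overview**

1. The cyclohexene ring is opened by a retro-Diels–Alder cut of its CH2–CH(Ph) and CH(C=O)–CH(prenyl) bonds. This gives an (E)-chalcone on the benzofuran and the terpene triene (E)-β-ocimene, whose ten carbons supply ring carbons C2–C5, the ring methyl and the prenyl chain.
2. Enabling feature: the phenol O–H on C6 of the benzofuran lies ortho to the C7 ketone. Phenolate O and ketone O close a six-membered chelate ring on boron (B–O–C=C–C=O), which locks the enone s-cis, lowers its LUMO and holds a chiral diol next to it.
3. The chalcone comes from Claisen–Schmidt condensation of 7-acetyl-6-hydroxy-4-methoxybenzofuran with benzaldehyde. That ketone comes from symmetric 2,6-dihydroxy-4-methoxyacetophenone by iodination, Sonogashira coupling and 5-endo-dig ring closure.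
4. The diene comes from 3-methyl-3-sulfolene (a temporary ring) by C2 prenylation and cheletropic loss of SO2, which fixes the E geometry.
5. Ring order: the furan ring first (step 3), then the cyclohexene ring with all three stereocentres in the last step (step 7).

Key step: step 7

Assumption: the borate of one VANOL enantiomer is taken to leave open the enone face that is Re at both alkene carbons; the ligand alone sets this sense, so the enantiomer that gives 15 is chosen by trial.

**Route**

Step 1
Reactants: 1 1-(2,6-dihydroxy-4-methoxyphenyl)ethanone
Product: 2 1-(2,6-dihydroxy-3-iodo-4-methoxyphenyl)ethanone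
Conditions: NIS (1.0 equiv), MeCN, 0 °C
Reagents that add atoms: N-iodosuccinimide, O=C1CCC(=O)N1I
Why: Electrophilic aromatic iodination: the two free ring positions of 1 are equivalent by symmetry and each is activated by two hydroxyls and the methoxy group, so one equivalent of NIS in the cold should stop at the mono-iodide while the chelated acetyl group is left alone.

Step 2
Reactants: 2 1-(2,6-dihydroxy-3-iodo-4-methoxyphenyl)ethanone; 3 ethynyl(trimethyl)silane
Product: 4 1-{2,6-dihydroxy-4-methoxy-3-[(trimethylsilyl)ethynyl]phenyl}ethanone
Conditions: PdCl2(PPh3)2 (3 mol%), CuI (5 mol%), Et3N, THF, 50 °C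
Reagents that add atoms: none
Why: Sonogashira coupling of an aryl iodide, which tolerates the free phenols and the ketone; the silyl cap blocks the second alkyne terminus.

Step 3
Reactants: 4 1-{2,6-dihydroxy-4-methoxy-3-[(trimethylsilyl)ethynyl]phenyl}ethanone
Product: 6 1-(6-hydroxy-4-methoxy-1-benzofuran-7-yl)ethanone, via ethynylphenol 5 (not isolated)
Conditions: Bu4NF (TBAF, 2.5 equiv), THF, 60 °C; then 1 M HCl
Reagents that add atoms: none
Why: Fluoride removes the silyl group and the phenoxide ortho to the alkyne then adds 5-endo-dig to the terminal alkyne carbon (fluoride-promoted cycloisomerisation of a 2-alkynylphenol to a benzofuran), the other hydroxyl having no alkyne within reach; a ring closure that had already begun in step 2 would end at the same product because fluoride also cleaves a silyl group from C2 of a benzofuran.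

Step 4
Reactants: 6 1-(6-hydroxy-4-methoxy-1-benzofuran-7-yl)ethanone; 7 benzaldehyde
Product: 8 (2E)-1-(6-hydroxy-4-methoxy-1-benzofuran-7-yl)-3-phenylprop-2-en-1-one
Conditions: KOH (50% aq), EtOH, rt; then 1 M HCl
Reagents that add atoms: none
Why: Claisen–Schmidt condensation (crossed aldol, E1cB dehydration) of the methyl ketone with non-enolisable benzaldehyde gives the conjugated E-enone, and the hydrogen-bonded phenol ortho to the carbonyl disfavours ring closure to the flavanone at room temperature.

Step 5
Reactants: 9 3-methyl-2,5-dihydrothiophene 1,1-dioxide; 10 1-bromo-3-methylbut-2-ene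
Product: 11 3-methyl-2-(3-methylbut-2-en-1-yl)-2,5-dihydrothiophene 1,1-dioxide (racemic)
Conditions: LiN(SiMe3)2 (1.1 equiv) added to 9 + 10, THF–DMPU, −78 °C
Reagents that add atoms: none
Why: Alkylation of an α-sulfonyl carbanion: deprotonation at C2 gives the allyl anion with the methyl group on its central carbon (favoured over the C5 anion, which would carry methyl on a charged terminus), and trapping in situ by the allylic bromide at −78 °C outruns ring opening of the anion; the new stereocentre is racemic and disappears in step 6.

Step 6
Reactants: 11 3-methyl-2-(3-methylbut-2-en-1-yl)-2,5-dihydrothiophene 1,1-dioxide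
Product: 12 (3E)-3,7-dimethylocta-1,3,6-triene ((E)-β-ocimene)
Conditions: neat, K2CO3 (solid, cat.), 130 °C, 20 mbar, product distilled as formed
Reagents that add atoms: none
Why: Thermal cheletropic extrusion of SO2 (suprafacial, disrotatory) in which the C2 substituent rotates outward, so the diene should form with the 3E geometry only and the isolated prenyl alkene is untouched.

Step 7
Reactants: 8 (2E)-1-(6-hydroxy-4-methoxy-1-benzofuran-7-yl)-3-phenylprop-2-en-1-one; 12 (3E)-3,7-dimethylocta-1,3,6-triene
Product: 15 (6-hydroxy-4-methoxy-1-benzofuran-7-yl)[(1R,2S,6R)-3-methyl-2-(3-methylbut-2-en-1-yl)-6-phenylcyclohex-3-en-1-yl]methanone, via chalcone spiroborate 13 (not isolated), via cycloadduct spiroborate 14 (not isolated)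
Conditions: VANOL (1.25 equiv, antipode that gives (1R,2S,6R)-15), BH3·THF (1.2 equiv), AcOH (1.25 equiv), THF, rt, volatiles removed; then 8, THF, rt; then 12 (5 equiv), rt; then H2O
Reagents that add atoms: none
Why: The acetoxyborane made from VANOL, BH3·THF and AcOH exchanges its acetate for the C6 phenolate of 8 and the C7 ketone oxygen closes a six-membered B–O–C=C–C=O chelate ring, so that in spiroborate 13 the enone is locked s-cis and LUMO-lowered; 12 then adds in a concerted, asynchronous normal-demand Diels–Alder reaction and water releases 15 from 14. The closest known reaction type is the chiral diol–boron promoted Diels–Alder reaction of 2'-hydroxychalcones with acyclic 1,3-dienes. The cyclohexene ring closes by intermolecular [4+2] cycloaddition, suprafacial on both partners, which makes the CH2–CH(Ph) and the CH(C=O)–CH(prenyl) bonds together. C1 and C6 keep the trans relation of the E-enone (stereospecific), C2 is set cis to the aroyl group by the endo transition state (aroyl chelate under the diene, E-substituent of the diene terminus pointing outward), and the absolute sense comes from the C2-symmetric VANOL, whose aryl wing covers one face of the bound enone so that the diene meets the face that is Re at both alkene carbons. The step needs regio-, endo- and facial selectivity and must spare the prenyl alkene and the furan C2=C3 bond: the chelate supplies activation, endo and facial control, only the conjugated E-diene unit of 12 can reach s-cis, and the orientation is set by the leading bond from the benzylic β-carbon to the unhindered CH2 terminus under the ortho-directing alkyl group at the other terminus. Because the ring methyl group of the diene directs the other way, some regioisomer is expected and would be removed by chromatography.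

**Compound list**

1 | 1-(2,6-dihydroxy-4-methoxyphenyl)ethanone | CC(=O)c1c(O)cc(OC)cc1O | starting material
2 | 1-(2,6-dihydroxy-3-iodo-4-methoxyphenyl)ethanone | CC(=O)c1c(O)cc(OC)c(I)c1O | intermediate
3 | ethynyl(trimethyl)silane | C#C[Si](C)(C)C | starting material
4 | 1-{2,6-dihydroxy-4-methoxy-3-[(trimethylsilyl)ethynyl]phenyl}ethanone | CC(=O)c1c(O)cc(OC)c(C#C[Si](C)(C)C)c1O | intermediate
5 | 1-(3-ethynyl-2,6-dihydroxy-4-methoxyphenyl)ethanone | CC(=O)c1c(O)cc(OC)c(C#C)c1O | intermediate (not isolated)
6 | 1-(6-hydroxy-4-methoxy-1-benzofuran-7-yl)ethanone | CC(=O)c1c(O)cc(OC)c2ccoc12 | intermediate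
7 | benzaldehyde | O=Cc1ccccc1 | starting material
8 | (2E)-1-(6-hydroxy-4-methoxy-1-benzofuran-7-yl)-3-phenylprop-2-en-1-one | COc1cc(O)c(C(=O)/C=C/c2ccccc2)c2occc12 | intermediate
9 | 3-methyl-2,5-dihydrothiophene 1,1-dioxide (3-methyl-3-sulfolene) | CC1=CCS(=O)(=O)C1 | starting material
10 | 1-bromo-3-methylbut-2-ene (prenyl bromide) | CC(C)=CCBr | starting material
11 | 3-methyl-2-(3-methylbut-2-en-1-yl)-2,5-dihydrothiophene 1,1-dioxide (racemic) | CC(C)=CCC1C(C)=CCS1(=O)=O | intermediate
12 | (3E)-3,7-dimethylocta-1,3,6-triene | C=C/C(C)=C/CC=C(C)C | intermediate
13 | spiroborate of the VANOL boron unit with the C6 phenolate and C7 ketone oxygen of 8 (tetracoordinate boron; the chiral axis is not expressible in SMILES) | COc1cc2O[B-]3(Oc4c(-c6c(O3)c7ccccc7cc6-c6ccccc6)c(-c5ccccc5)cc5ccccc45)[O+]=C(/C=C/c4ccccc4)c2c2occc12 | intermediate (not isolated)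
14 | the same VANOL spiroborate carrying the (1R,2S,6R)-cycloadduct | COc1cc2O[B-]3(Oc4c(-c6c(O3)c7ccccc7cc6-c6ccccc6)c(-c5ccccc5)cc5ccccc45)[O+]=C([C@@H]4[C@H](CC=C(C)C)C(C)=CC[C@H]4c4ccccc4)c2c2occc12 | intermediate (not isolated)
15 | (6-hydroxy-4-methoxy-1-benzofuran-7-yl)[(1R,2S,6R)-3-methyl-2-(3-methylbut-2-en-1-yl)-6-phenylcyclohex-3-en-1-yl]methanone | COc1cc(O)c(C(=O)[C@@H]2[C@H](CC=C(C)C)C(C)=CC[C@H]2c2ccccc2)c2occc12 | target

**Count and risks**

Total steps: 7. Longest linear sequence: 5 steps (steps 1, 2, 3, 4 and 7); steps 5 and 6 form the second branch.

Steps most likely to fail: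

1. Step 7. What may go wrong: facial control by the borate may be incomplete on this furan-fused chelate, the reaction may stall once the cycloadduct holds the boron, and the triene may be lost to acid-induced oligomerisation. The fallback sets out from 8 and 12 and comes back at 15. The two are combined without any promoter under high pressure (about 19 kbar, CH2Cl2, room temperature), where the intramolecular O–H···O=C hydrogen bond alone activates the enone. The endo adduct would then form as a racemate, that is 15 together with its mirror image (6-hydroxy-4-methoxy-1-benzofuran-7-yl)[(1S,2R,6S)-3-methyl-2-(3-methylbut-2-en-1-yl)-6-phenylcyclohex-3-en-1-yl]methanone F1. Preparative HPLC on a chiral stationary phase (amylose tris(3,5-dimethylphenylcarbamate)) would separate the two, so that stereocontrol by the promoter is replaced by resolution. This fallback does not improve the orientation of the cycloaddition; the regioisomer would still be removed by chromatography.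

2. Step 5. What may go wrong: ring opening of the sulfolene carbanion to a dienyl sulfinate, double alkylation, or alkylation at C5 instead of C2. The fallback sets out from 10 and comes back at 12, leaving out 11 and step 6. Zirconium-catalysed carboalumination of but-1-en-3-yne (Me3Al, Cp2ZrCl2, CH2Cl2, rt) adds methyl and aluminium syn across the alkyne and should give dimethyl[(1E)-2-methylbuta-1,3-dien-1-yl]alumane F2. Cross-coupling of this alkenylalane with 10 (Pd(PPh3)4, 5 mol%, THF, rt) at the primary allylic carbon, with retention of the alkene geometry, would give 12.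

3. Step 1. What may go wrong: over-iodination to the di-iodide and statistical mixtures, since both ring positions are equivalent and the mono-iodide is still strongly activated. The fallback sets out from 1 and comes back at 6, leaving out 2, 4 and steps 2 and 3. O-alkylation of one hydroxyl with 2-bromo-1,1-diethoxyethane (K2CO3, DMF, 100 °C; the second hydroxyl stays chelated to the ketone) should give 1-[2-(2,2-diethoxyethoxy)-6-hydroxy-4-methoxyphenyl]ethanone F3. Acid-promoted cyclodehydration (Amberlyst 15, chlorobenzene, reflux) would then close the furan ring at the only free position ortho to the ether oxygen and give 6.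

**Further compounds**

F1 | step 7 | (6-hydroxy-4-methoxy-1-benzofuran-7-yl)[(1S,2R,6S)-3-methyl-2-(3-methylbut-2-en-1-yl)-6-phenylcyclohex-3-en-1-yl]methanone (mirror image of 15, formed with 15 as the racemate) | COc1cc(O)c(C(=O)[C@H]2[C@@H](CC=C(C)C)C(C)=CC[C@@H]2c2ccccc2)c2occc12
F2 | step 5 | dimethyl[(1E)-2-methylbuta-1,3-dien-1-yl]alumane | C[Al](C)/C=C(/C=C)C
F3 | step 1 | 1-[2-(2,2-diethoxyethoxy)-6-hydroxy-4-methoxyphenyl]ethanone | CCOC(COc1cc(OC)cc(O)c1C(C)=O)OCC
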